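**Plan**
- Retrosynthesis: cut the C15–O ester bond (caffeic acid). Cut C9–C11 and take C8=CH2/C9–H back, through a C8 ketone, to a C9 ketone. Put back a sulfur bridge C18–S–C6 and a C2=C3 alkene. Cut C1–C10 and C4–C5 of ring A.
- Enabling feature: ring A is a cyclohexane fused cis to ring B (H-5 and CH3-20 on one face), and the C4 methyl C18 is syn to C6. Ring A is therefore the adduct of a C1–C4 diene with a ring B enone C5=C10, held together by a one-atom sulfur tether between C18 and C6 (a temporary thiolane).
- Forward: ring B is made first as a ketal-masked 4-sulfanyl-2-methylcyclohexenone and S-alkylated with a bromomethyl dienoate. The intramolecular Diels–Alder reaction closes ring A and the thiolane. Raney Ni then erases the tether, leaving CH3-18 and CH2-6.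
- The side chain is joined at C9 by Negishi coupling of the C9 enol triflate. Hydroboration, oxidation and methylenation finish ring B. Mitsunobu esterification with caffeic acid and tert-butyl ester cleavage end the route.
- Stereochemistry: C6 (temporary) comes from a CBS reduction inverted by Mitsunobu thiolation. C4, C5 and C10 are relayed from C6 in the cycloaddition. C9 comes from convex-face hydroboration, C13 from (R)-monomethyl 3-methylglutarate.

Key step: step 9

Remark on the structure: the SMILES encodes a cis-fused decalin with H-5, CH3-20 and CO2H-19 on one face and CH3-18 and the C9 side chain on the other. Labdane numbering is used (C17 = exocyclic CH2 on C8, C18/C19 on C4, C20 on C10, chain C11–C15 with C16 on C13).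
Assumption: 4-methoxy-3-methylphenol, (R)-monomethyl 3-methylglutarate and caffeic acid are taken as commercial.

**Step 1**
Reactants: 1 4-methoxy-3-methylphenol
Product: 2 4,4-dimethoxy-3-methylcyclohexa-2,5-dien-1-one
Conditions: PhI(OAc)2, MeOH, 0 °C to rt
Reagents that add atoms: methanol (CO)
Why: Oxidative dearomatisation of a p-methoxyphenol with trivalent iodine; methanol captures the phenoxenium ion at the methoxy-bearing carbon (quinone monoketal formation).

**Step 2**
Reactants: 2 4,4-dimethoxy-3-methylcyclohexa-2,5-dien-1-one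
Product: 3 4,4-dimethoxy-3-methylcyclohex-2-en-1-one
Conditions: H2 (1 atm), RhCl(PPh3)3 (5 mol %), benzene, rt
Reagents that add atoms: none
Why: Homogeneous hydrogenation with RhCl(PPh3)3 distinguishes alkenes by substitution, so the disubstituted C=C of the cross-conjugated dienone should be saturated and the methyl-bearing enone kept (the known 1,2-selective reduction of cross-conjugated dienones).

**Step 3**
Reactants: 3 4,4-dimethoxy-3-methylcyclohex-2-en-1-one
Product: 4 (1R)-4,4-dimethoxy-3-methylcyclohex-2-en-1-ol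
Conditions: (S)-2-methyl-CBS-oxazaborolidine (10 mol %), catecholborane, toluene, −78 °C
Reagents that add atoms: none
Why: Corey–Bakshi–Shibata reduction: the ketone binds the oxazaborolidine anti to the larger alkenyl arm (which also carries the quaternary ketal carbon), so the (S)-catalyst should give the (R)-allylic alcohol; this temporary centre becomes C6.

**Step 4**
Reactants: 4 (1R)-4,4-dimethoxy-3-methylcyclohex-2-en-1-ol
Product: 5 S-[(1S)-4,4-dimethoxy-3-methylcyclohex-2-en-1-yl] ethanethioate
Conditions: PPh3, DIAD, AcSH, THF, 0 °C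
Reagents that add atoms: thioacetic acid (CC(=O)S)
Why: Mitsunobu displacement with a thioacid is an SN2 reaction with inversion, giving the (S)-thioacetate; the SN2′ path would have to form a tertiary C–S bond next to the ketal and is disfavoured.

**Step 5**
Reactants: 6 acrolein; 7 tert-butyl acrylate
Product: 8 tert-butyl 3-hydroxy-2-methylidenepent-4-enoate (racemic)
Conditions: DABCO (0.3 equiv), 1,4-dioxane/H2O, rt
Reagents that add atoms: none
Why: Morita–Baylis–Hillman reaction: the ammonium enolate of the acrylate adds to the aldehyde carbon of acrolein; the carbinol centre is racemic and disappears in the next step.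

**Step 6**
Reactants: 8 tert-butyl 3-hydroxy-2-methylidenepent-4-enoate
Product: 9 tert-butyl (2Z)-2-(bromomethyl)penta-2,4-dienoate
Conditions: NBS, Me2S, CH2Cl2, 0 °C to rt
Reagents that add atoms: N-bromosuccinimide (O=C1CCC(=O)N1Br)
Why: Allylic bromination with transposition (SN2′ attack of bromide on the oxysulfonium-activated bis-allylic alcohol) gives the conjugated dienoate; the Z isomer (CH2Br cis to vinyl) is the usual, thermodynamically preferred outcome for such adducts.

**Step 7**
Reactants: 5 S-[(1S)-4,4-dimethoxy-3-methylcyclohex-2-en-1-yl] ethanethioate; 9 tert-butyl (2Z)-2-(bromomethyl)penta-2,4-dienoate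
Product: 11 tert-butyl (2Z)-2-({[(1S)-4,4-dimethoxy-3-methylcyclohex-2-en-1-yl]sulfanyl}methyl)penta-2,4-dienoate, via allylic thiol 10 (not isolated)
Conditions: K2CO3, degassed MeOH, 0 °C; then 9, 0 °C to rt
Reagents that add atoms: none
Why: Methanolysis of the thioacetate frees the thiolate, which is S-alkylated by the allylic bromide (SN2) without touching the C–S stereocentre or the alkene geometry; the ketal keeps the enone masked, so there is no Michael acceptor and no dienolate path to racemisation.

**Step 8**
Reactants: 11 ketal sulfide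
Product: 12 tert-butyl (2Z)-2-({[(1S)-3-methyl-4-oxocyclohex-2-en-1-yl]sulfanyl}methyl)penta-2,4-dienoate
Conditions: oxalic acid (aq.), THF, rt
Reagents that add atoms: water (O)
Why: Mild acid hydrolysis of the allylic dimethyl ketal (alkene-stabilised oxocarbenium ion) unmasks the enone and leaves the tert-butyl ester and the allylic sulfide alone.

**Step 9**
Reactants: 12 enone dienoate sulfide
Product: 13 tert-butyl (2aR,5aS,8aS,8bS)-5a-methyl-6-oxo-2a,5,5a,6,7,8,8a,8b-octahydro-2H-naphtho[1,8-bc]thiophene-2a-carboxylate (ring A cyclohexene with C2=C3, ring B cyclohexanone, thiolane C4–C18–S–C6–C5)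
Conditions: toluene (0.005 M), BHT, 130 °C, sealed tube
Reagents that add atoms: none
Why: Thermal intramolecular Diels–Alder reaction of type 1 (closest model: cyclisation of (Z)-nona-1,3,8-trienes with a heteroatom in the three-atom tether onto a cycloalkenone): the dienoate C1=C2–C3=C4 adds suprafacially to the enone bond C5=C10 in a concerted, asynchronous [4+2] event, C4–C5 (to the enone β-carbon) running ahead of C1–C10. Ring A closes as the cyclohexene of the cycloaddition, and the C18–S–C6 tether closes at the same time as a five-membered thiolane in the fused mode, which can only be cis for a tether on the inside (Z) position of the diene. Suprafacial addition to the ring alkene puts H-5 and CH3-10 on one face (cis-decalin); the diene is held on the sulfur-bearing face of ring B, so the (S)-C6 centre fixes the absolute sense at C5 and C10, and C4 follows from the tether geometry (C18 syn to C6, the ester syn to H-5 and CH3-10). Regiochemistry (C4 to C5, C1 to C10, not the orientation expected of the untethered partners) and facial selectivity are both secured by the short tether, and the C9 carbonyl lowers the LUMO of the otherwise inert trisubstituted alkene. The selectivity still needed is over the [1,5]-hydrogen shift of the (Z)-diene and over dimerisation, which high dilution, BHT and the lowest workable temperature should provide.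

**Step 10**
Reactants: 13 cycloadduct
Product: 14 tert-butyl (1S,4aS,8aS)-1,4a-dimethyl-5-oxodecahydronaphthalene-1-carboxylate
Conditions: Raney Ni (W-2), H2 (1 atm), EtOH, rt to 50 °C
Reagents that add atoms: none
Why: Raney Ni hydrogenolysis of both C–S bonds turns C18 into the C4 methyl and C6 into a methylene, and the C2=C3 alkene is hydrogenated under the same conditions; the ketone next to the quaternary C10 should survive.

**Step 11**
Reactants: 14 keto ester
Product: 16 tert-butyl (1S,4aS,8aS)-1,4a-dimethyl-5-(trifluoromethanesulfonyloxy)-1,2,3,4,4a,7,8,8a-octahydronaphthalene-1-carboxylate, via potassium enolate 15 (not isolated)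
Conditions: KN(SiMe3)2, THF, −78 °C; then PhNTf2, −78 to 0 °C
Reagents that add atoms: N-phenylbis(trifluoromethanesulfonimide) (O=S(=O)(N(c1ccccc1)S(=O)(=O)C(F)(F)F)C(F)(F)F)
Why: The ketone can enolise only toward C8 (C10 is quaternary and the ester has no α-hydrogen), so enolate formation and O-sulfonylation give a single enol triflate.

**Step 12**
Reactants: 17 (3R)-5-methoxy-3-methyl-5-oxopentanoic acid ((R)-monomethyl 3-methylglutarate)
Product: 18 methyl (3R)-5-hydroxy-3-methylpentanoate
Conditions: BH3·SMe2, THF, 0 °C to rt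
Reagents that add atoms: none
Why: Borane reduces the carboxylic acid (through the acyloxyborane) much faster than the methyl ester, which tells the two arms of the desymmetrised glutarate apart without touching the stereocentre.

**Step 13**
Reactants: 18 hydroxy ester
Product: 19 methyl (3R)-5-[(tert-butyldimethylsilyl)oxy]-3-methylpentanoate
Conditions: TBSCl, imidazole, DMF, 0 °C to rt
Reagents that add atoms: tert-butyldimethylsilyl chloride (CC(C)(C)[Si](C)(C)Cl)
Why: Silylation of the primary alcohol, done at once to forestall δ-lactone formation.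

**Step 14**
Reactants: 19 silyloxy ester
Product: 20 (3S)-5-[(tert-butyldimethylsilyl)oxy]-3-methylpentan-1-ol
Conditions: LiBH4, THF, MeOH (1 equiv), 0 °C to rt
Reagents that add atoms: none
Why: LiBH4 reduces the ester to the primary alcohol and leaves the silyl ether; the descriptor changes only because the priorities change.

**Step 15**
Reactants: 20 silyloxy alcohol
Product: 21 tert-butyl{[(3R)-5-iodo-3-methylpentyl]oxy}dimethylsilane
Conditions: I2, PPh3, imidazole, CH2Cl2, 0 °C to rt
Reagents that add atoms: iodine (II)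
Why: Appel-type iodination of the primary alcohol (SN2 on the alkoxyphosphonium ion).

**Step 16**
Reactants: 16 enol triflate; 21 iodide
Product: 23 tert-butyl (1S,4aS,8aS)-5-{(3S)-5-[(tert-butyldimethylsilyl)oxy]-3-methylpentyl}-1,4a-dimethyl-1,2,3,4,4a,7,8,8a-octahydronaphthalene-1-carboxylate, via alkylzinc iodide 22 (not isolated)
Conditions: 21, Zn dust, LiCl, THF, 40 °C; then 16, Pd(dppf)Cl2 (5 mol %), THF/DMA, 50 °C
Reagents that add atoms: none
Why: Negishi sp2–sp3 cross-coupling: zinc inserts into the primary C–I bond and zerovalent palladium (from Pd(dppf)Cl2) couples the alkylzinc with the enol triflate, the wide-bite-angle ligand favouring reductive elimination over β-hydride elimination; this forms C9–C11 and brings in C13.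

**Step 17**
Reactants: 23 C8=C9 alkene
Product: 25 tert-butyl (1S,4aS,5S,6S,8aS)-5-{(3S)-5-[(tert-butyldimethylsilyl)oxy]-3-methylpentyl}-6-hydroxy-1,4a-dimethyldecahydronaphthalene-1-carboxylate, via C8 alkylborane 24 (not isolated)
Conditions: BH3·THF, THF, 0 °C to rt; then NaOH (aq.), H2O2, 0 °C to rt
Reagents that add atoms: hydrogen peroxide (OO)
Why: Hydroboration–oxidation: boron goes to the less substituted C8 and hydrogen to C9 in a syn addition from the convex face of the cis-fused bicycle (the face of H-5 and CH3-10, away from ring A), which should set C9–H syn to the C10 methyl and the side chain on the ring A side; the C8 carbinol centre is removed in the next step.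

**Step 18**
Reactants: 25 C8 alcohol
Product: 26 tert-butyl (1S,4aS,5S,8aS)-5-{(3S)-5-[(tert-butyldimethylsilyl)oxy]-3-methylpentyl}-1,4a-dimethyl-6-oxodecahydronaphthalene-1-carboxylate
Conditions: Dess–Martin periodinane, NaHCO3, CH2Cl2, rt
Reagents that add atoms: none
Why: Dess–Martin oxidation under buffered, non-enolising conditions gives the C8 ketone without epimerising the adjacent C9 centre.

**Step 19**
Reactants: 26 C8 ketone
Product: 27 tert-butyl (1S,4aR,5R,8aS)-5-{(3S)-5-[(tert-butyldimethylsilyl)oxy]-3-methylpentyl}-1,4a-dimethyl-6-methylidenedecahydronaphthalene-1-carboxylate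
Conditions: Zn, CH2Br2, TiCl4, THF (reagent pre-formed); then 26, CH2Cl2, 0 °C to rt
Reagents that add atoms: dibromomethane (BrCBr)
Why: Non-basic methylenation with the zinc/titanium gem-dimetallic reagent (Takai–Lombardo olefination) converts the ketone into the exocyclic methylene without enolising it, so C9 keeps its configuration; the hindered tert-butyl ester is not attacked.

**Step 20**
Reactants: 27 silyl ether
Product: 28 tert-butyl (1S,4aR,5R,8aS)-5-[(3S)-5-hydroxy-3-methylpentyl]-1,4a-dimethyl-6-methylidenedecahydronaphthalene-1-carboxylate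
Conditions: Bu4NF, THF, 0 °C to rt
Reagents that add atoms: none
Why: Fluoride cleaves the primary silyl ether; the tert-butyl ester and the alkene are inert.

**Step 21**
Reactants: 28 C15 alcohol; 29 caffeic acid
Product: 30 tert-butyl (1S,4aR,5R,8aS)-5-[(3S)-5-{[(2E)-3-(3,4-dihydroxyphenyl)prop-2-enoyl]oxy}-3-methylpentyl]-1,4a-dimethyl-6-methylidenedecahydronaphthalene-1-carboxylate
Conditions: PPh3, DIAD, THF, 0 °C to rt
Reagents that add atoms: none
Why: Mitsunobu esterification: the carboxylic acid of caffeic acid is far more acidic than its phenols and is the group that is O-alkylated by the activated primary alcohol, so the catechol needs no protection; inversion at the CH2 carbon C15 has no stereochemical consequence.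

**Step 22**
Reactants: 30 caffeate tert-butyl ester
Product: 32 (1S,4aR,5R,8aS)-5-[(3S)-5-{[(2E)-3-(3,4-dihydroxyphenyl)prop-2-enoyl]oxy}-3-methylpentyl]-1,4a-dimethyl-6-methylidenedecahydronaphthalene-1-carboxylic acid (target), via tris(trimethylsilyl) derivative 31 (not isolated)
Conditions: TMSOTf, 2,6-lutidine, CH2Cl2, 0 °C; then MeOH, aq. citric acid, rt
Reagents that add atoms: none
Why: Silyl triflate buffered by 2,6-lutidine converts the tert-butyl ester into the silyl ester with loss of isobutene (no protic acid, so the exocyclic alkene is not isomerised) and silylates the phenols transiently; mild aqueous methanolysis then frees the acid and the catechol without touching the cinnamate ester.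

**Compound list**
1 | 4-methoxy-3-methylphenol | COc1ccc(O)cc1C | starting material
2 | 4,4-dimethoxy-3-methylcyclohexa-2,5-dien-1-one | COC1(OC)C=CC(=O)C=C1C | intermediate
3 | 4,4-dimethoxy-3-methylcyclohex-2-en-1-one | COC1(OC)CCC(=O)C=C1C | intermediate
4 | (1R)-4,4-dimethoxy-3-methylcyclohex-2-en-1-ol | O[C@@H]1CCC(OC)(OC)C(C)=C1 | intermediate
5 | S-[(1S)-4,4-dimethoxy-3-methylcyclohex-2-en-1-yl] ethanethioate | CC(=O)S[C@H]1CCC(OC)(OC)C(C)=C1 | intermediate
6 | acrolein | C=CC=O | starting material
7 | tert-butyl acrylate | C=CC(=O)OC(C)(C)C | starting material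
8 | tert-butyl 3-hydroxy-2-methylidenepent-4-enoate (racemic) | C=CC(O)C(=C)C(=O)OC(C)(C)C | intermediate
9 | tert-butyl (2Z)-2-(bromomethyl)penta-2,4-dienoate | C=C/C=C(\CBr)C(=O)OC(C)(C)C | intermediate
10 | (1S)-4,4-dimethoxy-3-methylcyclohex-2-ene-1-thiol (present as its potassium thiolate, not isolated) | S[C@H]1CCC(OC)(OC)C(C)=C1 | intermediate
11 | tert-butyl (2Z)-2-({[(1S)-4,4-dimethoxy-3-methylcyclohex-2-en-1-yl]sulfanyl}methyl)penta-2,4-dienoate | C=C/C=C(\CS[C@H]1CCC(OC)(OC)C(C)=C1)C(=O)OC(C)(C)C | intermediate
12 | tert-butyl (2Z)-2-({[(1S)-3-methyl-4-oxocyclohex-2-en-1-yl]sulfanyl}methyl)penta-2,4-dienoate | C=C/C=C(\CS[C@H]1CCC(=O)C(C)=C1)C(=O)OC(C)(C)C | intermediate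
13 | tert-butyl (2aR,5aS,8aS,8bS)-5a-methyl-6-oxo-2a,5,5a,6,7,8,8a,8b-octahydro-2H-naphtho[1,8-bc]thiophene-2a-carboxylate (labdane numbering 4R,5S,6S,10S) | CC(C)(C)OC(=O)[C@]12C=CC[C@]3(C)C(=O)CC[C@H](SC1)[C@H]23 | intermediate
14 | tert-butyl (1S,4aS,8aS)-1,4a-dimethyl-5-oxodecahydronaphthalene-1-carboxylate | O=C1CCC[C@H]2[C@]1(C)CCC[C@]2(C)C(=O)OC(C)(C)C | intermediate
15 | potassium enolate of 14 (C8=C9–OK, not isolated) | [K+].[O-]C1=CCC[C@H]2[C@]1(C)CCC[C@]2(C)C(=O)OC(C)(C)C | intermediate
16 | tert-butyl (1S,4aS,8aS)-1,4a-dimethyl-5-(trifluoromethanesulfonyloxy)-1,2,3,4,4a,7,8,8a-octahydronaphthalene-1-carboxylate | O=S(=O)(OC1=CCC[C@H]2[C@]1(C)CCC[C@]2(C)C(=O)OC(C)(C)C)C(F)(F)F | intermediate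
17 | (3R)-5-methoxy-3-methyl-5-oxopentanoic acid | C[C@@H](CC(=O)OC)CC(=O)O | starting material
18 | methyl (3R)-5-hydroxy-3-methylpentanoate | C[C@@H](CC(=O)OC)CCO | intermediate
19 | methyl (3R)-5-[(tert-butyldimethylsilyl)oxy]-3-methylpentanoate | C[C@@H](CC(=O)OC)CCO[Si](C)(C)C(C)(C)C | intermediate
20 | (3S)-5-[(tert-butyldimethylsilyl)oxy]-3-methylpentan-1-ol | C[C@@H](CCO)CCO[Si](C)(C)C(C)(C)C | intermediate
21 | tert-butyl{[(3R)-5-iodo-3-methylpentyl]oxy}dimethylsilane | C[C@@H](CCI)CCO[Si](C)(C)C(C)(C)C | intermediate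
22 | {(3R)-5-[(tert-butyldimethylsilyl)oxy]-3-methylpentyl}zinc iodide (not isolated) | C[C@@H](CC[Zn]I)CCO[Si](C)(C)C(C)(C)C | intermediate
23 | tert-butyl (1S,4aS,8aS)-5-{(3S)-5-[(tert-butyldimethylsilyl)oxy]-3-methylpentyl}-1,4a-dimethyl-1,2,3,4,4a,7,8,8a-octahydronaphthalene-1-carboxylate | C[C@@H](CCC1=CCC[C@H]2[C@]1(C)CCC[C@]2(C)C(=O)OC(C)(C)C)CCO[Si](C)(C)C(C)(C)C | intermediate
24 | C8 alkylborane from 23 (BH2 on C8 and H on C9, both on the face of CH3-20; not isolated) | B[C@H]1CC[C@H]2[C@](C)(CCC[C@]2(C)C(=O)OC(C)(C)C)[C@@H]1CC[C@H](C)CCO[Si](C)(C)C(C)(C)C | intermediate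
25 | tert-butyl (1S,4aS,5S,6S,8aS)-5-{(3S)-5-[(tert-butyldimethylsilyl)oxy]-3-methylpentyl}-6-hydroxy-1,4a-dimethyldecahydronaphthalene-1-carboxylate | O[C@H]1CC[C@H]2[C@](C)(CCC[C@]2(C)C(=O)OC(C)(C)C)[C@@H]1CC[C@H](C)CCO[Si](C)(C)C(C)(C)C | intermediate
26 | tert-butyl (1S,4aS,5S,8aS)-5-{(3S)-5-[(tert-butyldimethylsilyl)oxy]-3-methylpentyl}-1,4a-dimethyl-6-oxodecahydronaphthalene-1-carboxylate | O=C1CC[C@H]2[C@](C)(CCC[C@]2(C)C(=O)OC(C)(C)C)[C@@H]1CC[C@H](C)CCO[Si](C)(C)C(C)(C)C | intermediate
27 | tert-butyl (1S,4aR,5R,8aS)-5-{(3S)-5-[(tert-butyldimethylsilyl)oxy]-3-methylpentyl}-1,4a-dimethyl-6-methylidenedecahydronaphthalene-1-carboxylate | C=C1CC[C@H]2[C@](C)(CCC[C@]2(C)C(=O)OC(C)(C)C)[C@@H]1CC[C@H](C)CCO[Si](C)(C)C(C)(C)C | intermediate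
28 | tert-butyl (1S,4aR,5R,8aS)-5-[(3S)-5-hydroxy-3-methylpentyl]-1,4a-dimethyl-6-methylidenedecahydronaphthalene-1-carboxylate | C=C1CC[C@H]2[C@](C)(CCC[C@]2(C)C(=O)OC(C)(C)C)[C@@H]1CC[C@H](C)CCO | intermediate
29 | caffeic acid, (2E)-3-(3,4-dihydroxyphenyl)prop-2-enoic acid | O=C(O)/C=C/c1ccc(O)c(O)c1 | starting material
30 | tert-butyl (1S,4aR,5R,8aS)-5-[(3S)-5-{[(2E)-3-(3,4-dihydroxyphenyl)prop-2-enoyl]oxy}-3-methylpentyl]-1,4a-dimethyl-6-methylidenedecahydronaphthalene-1-carboxylate | C=C1CC[C@H]2[C@](C)(CCC[C@]2(C)C(=O)OC(C)(C)C)[C@@H]1CC[C@H](C)CCOC(=O)/C=C/c1ccc(O)c(O)c1 | intermediate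
31 | trimethylsilyl ester bis(trimethylsilyl) aryl ether of the target (not isolated) | C=C1CC[C@H]2[C@](C)(CCC[C@]2(C)C(=O)O[Si](C)(C)C)[C@@H]1CC[C@H](C)CCOC(=O)/C=C/c1ccc(O[Si](C)(C)C)c(O[Si](C)(C)C)c1 | intermediate
32 | (1S,4aR,5R,8aS)-5-[(3S)-5-{[(2E)-3-(3,4-dihydroxyphenyl)prop-2-enoyl]oxy}-3-methylpentyl]-1,4a-dimethyl-6-methylidenedecahydronaphthalene-1-carboxylic acid | C=C1CC[C@H]2[C@](C)(CCC[C@]2(C)C(=O)O)[C@@H]1CC[C@H](C)CCOC(=O)/C=C/c1ccc(O)c(O)c1 | target

**Step count**
Total: 22 steps. Longest linear sequence: 16 steps (steps 1–4, 7–11, 16–22).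

**Steps most likely to fail**

Step 9. The cycloaddition may be too slow to compete with a [1,5]-hydrogen shift in the (Z)-diene or with a 1,3-shift of sulfur in the two allylic sulfide units, because both π partners are electron-poor and two quaternary carbons are formed. The fallback sets out from 9 (with 5 as before) and comes back at 14; it makes the diene electron-rich so that the cycloaddition runs with normal electron demand. Ester 9 is reduced with (i-Bu)2AlH (CH2Cl2, −78 °C) to (2Z)-2-(bromomethyl)penta-2,4-dien-1-ol F1 and silylated (TBSCl, imidazole) to its tert-butyldimethylsilyl ether F2. Thiol 10, freed from 5 as in step 7, is S-alkylated with F2 to the ketal sulfide F3, and aqueous oxalic acid gives the enone F4. Heating in toluene (or Me2AlCl at low temperature, now possible without the tert-butyl ester) should give the silyloxymethyl cycloadduct F5 with the same tether-controlled stereochemistry. Raney Ni/H2 gives the keto silyl ether F6, Bu4NF the keto alcohol F7, TEMPO/PhI(OAc)2 in aqueous MeCN the keto acid F8, and tert-butyl 2,2,2-trichloroacetimidate with BF3·OEt2 the ester 14.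

Step 17. Facial selectivity may be poor, with borane adding from the ring A face and giving the C9 epimer. The fallback sets out from 23 and comes back at 26; it sets C9 under thermodynamic instead of kinetic control. The epimeric alcohol, the (8R,9R)-diastereomer of 25 F9, is oxidised as in step 18 to the 9-epi ketone F10, which is equilibrated through its enolate (NaOMe, MeOH, rt). In the favoured conformer of the cis-decalin (C1 axial on ring B, the C4 methyl equatorial on ring A) the side chain of 26 is equatorial and that of F10 axial, so 26 should dominate; it is separated and the remainder recycled.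

Step 3. Enantioselectivity may be insufficient, since the two flanks of the carbonyl (CH= and CH2) differ little at the α-positions, and every later stereocentre inherits this. The fallback sets out from 3 and comes back at 4; it uses resolution instead of asymmetric induction. NaBH4/CeCl3·7H2O (MeOH, −78 °C) gives the racemic allylic alcohol F11. Lipase-mediated acylation (Burkholderia cepacia lipase, vinyl acetate) should acylate the (R)-enantiomer to the (1R)-acetate F12 and leave the (1S)-alcohol F13. After separation, K2CO3/MeOH converts F12 into 4; F13 can be brought into the same series by Mitsunobu inversion with acetic acid.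

**Further compounds**
F1 | step 9 | (2Z)-2-(bromomethyl)penta-2,4-dien-1-ol | C=C/C=C(\CBr)CO
F2 | step 9 | {[(2Z)-2-(bromomethyl)penta-2,4-dien-1-yl]oxy}(tert-butyl)dimethylsilane | C=C/C=C(\CBr)CO[Si](C)(C)C(C)(C)C
F3 | step 9 | ketal sulfide, CH2OTBS analogue of 11 | C=C/C=C(\CS[C@H]1CCC(OC)(OC)C(C)=C1)CO[Si](C)(C)C(C)(C)C
F4 | step 9 | enone, CH2OTBS analogue of 12 | C=C/C=C(\CS[C@H]1CCC(=O)C(C)=C1)CO[Si](C)(C)C(C)(C)C
F5 | step 9 | cycloadduct, CH2OTBS analogue of 13 | CC(C)(C)[Si](C)(C)OC[C@]12C=CC[C@]3(C)C(=O)CC[C@H](SC1)[C@H]23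
F6 | step 9 | keto silyl ether, CH2OTBS analogue of 14 | O=C1CCC[C@H]2[C@]1(C)CCC[C@]2(C)CO[Si](C)(C)C(C)(C)C
F7 | step 9 | keto alcohol, CH2OH analogue of 14 | O=C1CCC[C@H]2[C@]1(C)CCC[C@]2(C)CO
F8 | step 9 | (1S,4aS,8aS)-1,4a-dimethyl-5-oxodecahydronaphthalene-1-carboxylic acid | O=C1CCC[C@H]2[C@]1(C)CCC[C@]2(C)C(=O)O
F9 | step 17 | (8R,9R)-diastereomer of 25 (labdane numbering) | O[C@@H]1CC[C@H]2[C@](C)(CCC[C@]2(C)C(=O)OC(C)(C)C)[C@H]1CC[C@H](C)CCO[Si](C)(C)C(C)(C)C
F10 | step 17 | C9 epimer of 26 | O=C1CC[C@H]2[C@](C)(CCC[C@]2(C)C(=O)OC(C)(C)C)[C@H]1CC[C@H](C)CCO[Si](C)(C)C(C)(C)C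
F11 | step 3 | 4,4-dimethoxy-3-methylcyclohex-2-en-1-ol (racemic) | OC1CCC(OC)(OC)C(C)=C1
F12 | step 3 | (1R)-4,4-dimethoxy-3-methylcyclohex-2-en-1-yl acetate | CC(=O)O[C@@H]1CCC(OC)(OC)C(C)=C1
F13 | step 3 | (1S)-4,4-dimethoxy-3-methylcyclohex-2-en-1-ol | O[C@H]1CCC(OC)(OC)C(C)=C1
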